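4 questions stand on one flask, and the north-east run is that same flask, followed up to 15.0 min.

all flasks: starting material 0.0050 M; free catalyst 50 µM

|  | coupling partner | temperature | remark | time |
|---|---|---|---|---|
| north-east | 4 mM | 20 °C | the very flask that is asked about, followed so far |  |
| north | 4 mM | 5 °C | run made earlier |  |
| flask | 4.00 mM | 20 °C |  | 20 min |

- north-east (time / min: product / %, starting material / %): 0.833: 7, 92; 2.50: 11, 88; 5.00: 11, 88; 6.00: 11, 89; 10.0: 10, 86; 12.0: 12, 86; 15.0: 14, 84
- north (time / min: product / %, starting material / %): 2.00: 12, 84; 5.00: 21, 81; 10.0: 30, 73; 12.0: 31, 72; 20.0: 34, 69; 25.0: 31, 68; 30.0: 32, 69

(each reading ± 2 percentage points)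

- ochre: at 20 min raise the temperature by 25 K, then wait 6.0 min
- green: at 20 min add coupling partner, 100% of the amount charged, then wait 6.0 min
- violet: at 20 min add free catalyst, 100% of the amount charged, then wait 6.0 min
- amber: change nothing and wait 6.0 min more
- blue: at 20 min take out 90% of the product then present, then wait 6.0 min

- product, in percent of the starting material first charged, at 20 min
- the option that brings most further product ("none" if no option brings more than 2 percentage points) (ochre / green / violet / amber / blue / none)
- product present, with what was taken out counted in, in percent of the starting material first charged, after green
- product present, with what was taken out counted in, in percent of the starting material first charged, after amber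

- removed product is counted in
- the earlier runs were read with a standard deviation of 2 percentage points
- additions bring no volume worth counting

I compare the rate of product at two moments in the north-east run. From 0.833 min to 5.00 min the product gains 4 percentage points, and from 5.00 min to 15.0 min it gains 3 points. The rate drifts down as the clock runs, so I multiply each rate by the mean time of its interval. I call this result L, the points of product gained each time the clock grows by a factor e:

L(early) = 2.8 points
L(late) = 3 points

These two values, read from scattered readings, lie close, so I take L = 2.9 points.

There are two ways to reach 20 min:

straight line from the late rate: 15.5%
L times the logarithm of the time ratio: 14.8%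

They differ by 0.70 points, less than the scatter of a reading. Both start from the same last reading, so this nearness is no check. It says that the choice of curve matters little up to this time, and I carry about 15.2%. At 10 times that time they part: the line says 69.5% and L says 21.5%. The line cheats, since it holds a steady rate while the readings show a falling one.

So I commit to L. Waiting gains 0.76 points, which puts amber at 15.6%. Coupling partner is the limiting reagent. If L follows it, green gains about 1.5 points and reaches 16.4%. Warming looks wrong: at 10.0 min the colder north run reads 30% and the north-east run 10%. Fresh catalyst should restart the clock, and the north-east run read 11% at 6.00 min, so I choose violet. Removal I cannot read from these runs.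

The forecast says 15%, violet, 18% after green and 16.5% after amber, with “Fresh catalyst should give another burst of about 10 points”. It agrees with my choice, but its green and amber stand above mine.

The flask gives 16.8%. The best option is violet, gaining 7.9 points, with 18.2% after green and 17.5% after amber.

    starting material + free catalyst ⇌ catalyst intermediate A (K = 200 /M, k = 580 /M/s, Ea = 37.0 kJ/mol, ΔH = −52.0 kJ/mol)
    coupling partner + catalyst intermediate A ⇌ catalyst intermediate B (K = 120 /M, k = 880 /M/s, Ea = 38.0 kJ/mol, ΔH = −52.0 kJ/mol)
    catalyst intermediate B ⇌ free catalyst + product (K = 0.0180 M, k = 3.30 /s, Ea = 65.0 kJ/mol, ΔH = −35.0 kJ/mol)
    2 free catalyst → spent catalyst (k = 3300 /M/s, Ea = 24.0 kJ/mol)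
    (constants at 20 °C)

Left 10 times as long, this flask holds 22.3%; L gave 21.5%. The forecast's 15% stands within its margin at this charge, but the answer to "now" has moved 5 points once coupling partner reaches 5.92 mM. The neighbouring flask holds 0.0068 M of coupling partner, 1.36 equiv against starting material. If L and the whole curve follow that charge, L grows by a factor 1.70 to 4.9 points, and the flask's 16.8% becomes 28.6%. At 20 min the neighbouring flask stands at 23.7%.

The numbers in the tables stem from a simulated flask for substances that don't exist.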